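**Strategy.** Ring B (C1' on coumarin C3, C2'H, C3'=O, C4' carbinol with prenyl, C5'H2, C6'=O) is read as a 2-aryl-5-prenylquinone whose C4'–C5' oxirane has been reduced at C5'. The key step is an enantioselective Weitz–Scheffer epoxidation of the C6' dimethyl monoketal of that quinone. A chiral peroxide adds to C5', the only open β-carbon of the single free (C3') carbonyl, and closes the oxirane, forming the C5'–O and C4'–O bonds and fixing C4'. The precursor is an achiral cross-conjugated dienone, made by trivalent-iodine oxidation of a para-methoxyphenol whose two ring-B oxygens are differentiated from the outset. Afterwards C5'–O is cleaved reductively.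

Key step: step 6

Assumption: the L-(+)-tartrate-modified peroxide is taken to give the (4'R,5'S)-oxirane; if the sense of induction proves opposite, the D-(–)-ester is used with no other change.

Remarks on the chemistry:
- The oxirane needed is (4'R,5'S). Its C4'–O bond is never broken, and this maps onto (4'R) in the target.
- Trityl hydroperoxide is treated as a purchased reagent.
- C3' is held as a carbinol while the oxirane is opened. With both ring-B carbonyls free, each oxirane carbon would be α to a ketone and the ene-dione itself would be reducible by selenide.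

**Step 1**
Reactants: 1 2-hydroxy-4-methoxybenzaldehyde; 2 (5-bromo-2-methoxyphenyl)acetic acid
Product: 3 3-(5-bromo-2-methoxyphenyl)-7-methoxy-2H-chromen-2-one
Conditions: Ac2O, Et3N, 120 °C
Reagents that add atoms: none
Why: Perkin–Oglialoro condensation (O-acylation, intramolecular aldol-type condensation, dehydration) should give the 3-arylcoumarin, with bromine marking the future C3' oxygen and the methoxy group marking C6', so the two ring-B oxygens never need to be told apart later.

**Step 2**
Reactants: 3 3-(5-bromo-2-methoxyphenyl)-7-methoxy-2H-chromen-2-one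
Product: 5 3-(5-hydroxy-2-methoxyphenyl)-7-methoxy-2H-chromen-2-one, via aryl pinacol boronate 4 (not isolated)
Conditions: B2pin2, Pd(dppf)Cl2, KOAc, 1,4-dioxane, 90 °C; then 30% aq. H2O2, aq. NaHCO3, THF, 0 °C to rt
Reagents that add atoms: bis(pinacolato)diboron, CC1(C)OB(OC1(C)C)B1OC(C)(C)C(C)(C)O1 (boryl group of 4); hydrogen peroxide, OO (phenol oxygen of 5)
Why: Miyaura borylation of the aryl bromide followed by peroxide-induced 1,2-shift of the aryl group from boron to oxygen should give the phenol under near-neutral conditions that spare the lactone.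

**Step 3**
Reactants: 5 3-(5-hydroxy-2-methoxyphenyl)-7-methoxy-2H-chromen-2-one
Product: 6 3-(5-hydroxy-4-iodo-2-methoxyphenyl)-7-methoxy-2H-chromen-2-one
Conditions: I2, NaHCO3, THF/H2O, 0 °C to rt
Reagents that add atoms: iodine, II
Why: Electrophilic aromatic iodination through the phenoxide goes ortho to the oxygen because the para carbon carries the methoxy group, and of the two ortho carbons C2' is shielded by the coumarin, so C4' should be substituted.

**Step 4**
Reactants: 6 3-(5-hydroxy-4-iodo-2-methoxyphenyl)-7-methoxy-2H-chromen-2-one; 7 tributyl(3-methylbut-2-en-1-yl)stannane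
Product: 8 3-[5-hydroxy-2-methoxy-4-(3-methylbut-2-en-1-yl)phenyl]-7-methoxy-2H-chromen-2-one
Conditions: Pd(PPh3)4, DMF, 90 °C
Reagents that add atoms: none
Why: Stille coupling at the aryl iodide with zerovalent palladium should transfer the prenyl group through its tin-bearing carbon to give the linear isomer, and the neutral conditions tolerate the free phenol and the lactone.

**Step 5**
Reactants: 8 3-[5-hydroxy-2-methoxy-4-(3-methylbut-2-en-1-yl)phenyl]-7-methoxy-2H-chromen-2-one
Product: 9 3-[6,6-dimethoxy-4-(3-methylbut-2-en-1-yl)-3-oxocyclohexa-1,4-dien-1-yl]-7-methoxy-2H-chromen-2-one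
Conditions: PhI(OAc)2, MeOH, 0 °C
Reagents that add atoms: methanol, CO
Why: Oxidative dearomatisation of a para-methoxyphenol by trivalent iodine lets methanol add to the methoxy-bearing carbon para to the phenol, so the ketal should form only at C6' and the ketone only at C3'.

**Step 6**
Reactants: 9 3-[6,6-dimethoxy-4-(3-methylbut-2-en-1-yl)-3-oxocyclohexa-1,4-dien-1-yl]-7-methoxy-2H-chromen-2-one
Product: 10 3-[(4R,5S)-4,5-epoxy-6,6-dimethoxy-4-(3-methylbut-2-en-1-yl)-3-oxocyclohex-1-en-1-yl]-7-methoxy-2H-chromen-2-one
Conditions: Ph3COOH, NaN(SiMe3)2, L-(+)-diisopropyl tartrate, 4 Å MS, toluene, –60 °C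
Reagents that add atoms: trityl hydroperoxide, OOC(c1ccccc1)(c1ccccc1)c1ccccc1
Why: Sodium trityl peroxide, held in a chiral sodium tartrate aggregate, should add in conjugate fashion to C5' of the C3' dienone, and the C4' enolate then attacks the near peroxide oxygen and expels trityloxide. This is a Weitz–Scheffer epoxidation, and the closest known reaction type is the tartrate-mediated nucleophilic epoxidation of quinone monoketals that carry a prenyl group on the α-carbon. The oxirane closes by 3-exo-tet displacement at oxygen. C4' (R) and C5' (S) arise together in the cis-fused ring, and since 9 has no stereocentre the face of attack is set by the chiral tartrate–peroxide aggregate alone. Site selectivity among C5', C1' and coumarin C4 is needed: C1' is fully substituted and flanked by the coumarin and the ketal, coumarin C4 is deactivated by the push–pull with the 7-methoxy group, and the C6' ketal leaves C3' as the only activating carbonyl. The bulky anhydrous peroxide at low temperature should spare the lactone and the electron-rich prenyl alkene.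

**Step 7**
Reactants: 10 3-[(4R,5S)-4,5-epoxy-6,6-dimethoxy-4-(3-methylbut-2-en-1-yl)-3-oxocyclohex-1-en-1-yl]-7-methoxy-2H-chromen-2-one
Product: 12 3-[(4S,5S)-4,5-epoxy-3-hydroxy-4-(3-methylbut-2-en-1-yl)-6-oxocyclohex-1-en-1-yl]-7-methoxy-2H-chromen-2-one (C3' epimers), via epoxy carbinol ketal 11 (not isolated)
Conditions: NaBH4, CeCl3·7H2O, MeOH, –78 °C; then 1 M aq. HCl to pH 2, THF, 0 °C to rt
Reagents that add atoms: water, O
Why: Luche reduction should deliver hydride 1,2 to the C3' enone carbonyl (the carbinol configuration is immaterial because step 9 reoxidises it) and dilute acid then hydrolyses the allylic C6' ketal, so that C5' becomes the α-carbon of the only ketone and the ring alkene is a plain enone and not an ene-dione.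

**Step 8**
Reactants: 12 3-[(4S,5S)-4,5-epoxy-3-hydroxy-4-(3-methylbut-2-en-1-yl)-6-oxocyclohex-1-en-1-yl]-7-methoxy-2H-chromen-2-one (C3' epimers)
Product: 13 3-[(4R)-3,4-dihydroxy-4-(3-methylbut-2-en-1-yl)-6-oxocyclohex-1-en-1-yl]-7-methoxy-2H-chromen-2-one (C3' epimers)
Conditions: PhSeSePh, NaBH4, EtOH (gives Na[PhSeB(OEt)3]); then AcOH, 0 °C
Reagents that add atoms: none
Why: In this organoselenium reduction of an α,β-epoxy ketone the selenolate should open the oxirane by SN2 attack at the secondary C5' next to the C6' ketone, a second selenolate removes selenium to give the enol that acetic acid protonates, and the untouched C4'–O bond keeps its configuration.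

**Step 9**
Reactants: 13 3-[(4R)-3,4-dihydroxy-4-(3-methylbut-2-en-1-yl)-6-oxocyclohex-1-en-1-yl]-7-methoxy-2H-chromen-2-one (C3' epimers)
Product: 14 3-[(4R)-4-hydroxy-4-(3-methylbut-2-en-1-yl)-3,6-dioxocyclohex-1-en-1-yl]-7-methoxy-2H-chromen-2-one
Conditions: Dess–Martin periodinane, NaHCO3, CH2Cl2, 0 °C
Reagents that add atoms: none
Why: Dess–Martin oxidation should convert the secondary allylic C3' carbinol of both epimers into the ketone while the tertiary C4' hydroxyl cannot be oxidised, and the buffered, cold conditions guard against loss of water to the quinone.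

**Compound list**

1 | 2-hydroxy-4-methoxybenzaldehyde | COc1ccc(C=O)c(O)c1 | starting material
2 | (5-bromo-2-methoxyphenyl)acetic acid | COc1ccc(Br)cc1CC(=O)O | starting material
3 | 3-(5-bromo-2-methoxyphenyl)-7-methoxy-2H-chromen-2-one | COc1ccc2cc(-c3cc(Br)ccc3OC)c(=O)oc2c1 | intermediate
4 | 7-methoxy-3-[2-methoxy-5-(4,4,5,5-tetramethyl-1,3,2-dioxaborolan-2-yl)phenyl]-2H-chromen-2-one (aryl pinacol boronate) | COc1ccc2cc(-c3cc(B4OC(C)(C)C(C)(C)O4)ccc3OC)c(=O)oc2c1 | intermediate
5 | 3-(5-hydroxy-2-methoxyphenyl)-7-methoxy-2H-chromen-2-one | COc1ccc2cc(-c3cc(O)ccc3OC)c(=O)oc2c1 | intermediate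
6 | 3-(5-hydroxy-4-iodo-2-methoxyphenyl)-7-methoxy-2H-chromen-2-one | COc1ccc2cc(-c3cc(O)c(I)cc3OC)c(=O)oc2c1 | intermediate
7 | tributyl(3-methylbut-2-en-1-yl)stannane | CCCC[Sn](CCCC)(CCCC)CC=C(C)C | starting material
8 | 3-[5-hydroxy-2-methoxy-4-(3-methylbut-2-en-1-yl)phenyl]-7-methoxy-2H-chromen-2-one | COc1ccc2cc(-c3cc(O)c(CC=C(C)C)cc3OC)c(=O)oc2c1 | intermediate
9 | 3-[6,6-dimethoxy-4-(3-methylbut-2-en-1-yl)-3-oxocyclohexa-1,4-dien-1-yl]-7-methoxy-2H-chromen-2-one (C6' dimethyl monoketal of the quinone) | COc1ccc2cc(C3=CC(=O)C(CC=C(C)C)=CC3(OC)OC)c(=O)oc2c1 | intermediate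
10 | 3-[(4R,5S)-4,5-epoxy-6,6-dimethoxy-4-(3-methylbut-2-en-1-yl)-3-oxocyclohex-1-en-1-yl]-7-methoxy-2H-chromen-2-one | COc1ccc2cc(C3=CC(=O)[C@]4(CC=C(C)C)O[C@@H]4C3(OC)OC)c(=O)oc2c1 | intermediate
11 | 3-[(4S,5S)-4,5-epoxy-3-hydroxy-6,6-dimethoxy-4-(3-methylbut-2-en-1-yl)cyclohex-1-en-1-yl]-7-methoxy-2H-chromen-2-one, C3' epimers, oxirane as in 10 (epoxy carbinol ketal) | COc1ccc2cc(C3=CC(O)[C@]4(CC=C(C)C)O[C@@H]4C3(OC)OC)c(=O)oc2c1 | intermediate
12 | 3-[(4S,5S)-4,5-epoxy-3-hydroxy-4-(3-methylbut-2-en-1-yl)-6-oxocyclohex-1-en-1-yl]-7-methoxy-2H-chromen-2-one, C3' epimers, oxirane as in 10 | COc1ccc2cc(C3=CC(O)[C@]4(CC=C(C)C)O[C@@H]4C3=O)c(=O)oc2c1 | intermediate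
13 | 3-[(4R)-3,4-dihydroxy-4-(3-methylbut-2-en-1-yl)-6-oxocyclohex-1-en-1-yl]-7-methoxy-2H-chromen-2-one, C3' epimers | COc1ccc2cc(C3=CC(O)[C@@](O)(CC=C(C)C)CC3=O)c(=O)oc2c1 | intermediate
14 | 3-[(4R)-4-hydroxy-4-(3-methylbut-2-en-1-yl)-3,6-dioxocyclohex-1-en-1-yl]-7-methoxy-2H-chromen-2-one | COc1ccc2cc(C3=CC(=O)[C@@](O)(CC=C(C)C)CC3=O)c(=O)oc2c1 | target

In 11–13 the C3' centre is left without a descriptor because it is not controlled and is removed in step 9. The change of the C4' descriptor between 10 and 11/12 reflects only the priority order, not the geometry.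

**Totals.** Total step count: 9. Longest linear sequence: 9 steps (1 or 2 to 14).

**Steps most likely to fail**

Step 6. The tartrate aggregate may discriminate poorly between the two faces of a dienone that has no coordinating hydroxyl, and the peroxide may attack the lactone or coumarin C4 competitively. The fallback replaces reagent control by auxiliary control and sets out from 9. Transketalisation with (1R,2R)-1,2-diphenylethane-1,2-diol (PPTS, benzene, 4 Å MS) should give the hydrobenzoin ketal dienone F1. An achiral Weitz–Scheffer epoxidation (t-BuOOH, DBU, CH2Cl2) should then give diastereomers that can be separated on silica, of which the (4'R,5'S)-epoxy hydrobenzoin ketal F2 is carried on; the antipodal diol is used if it favours that isomer. NaBH4 with CeCl3·7H2O should give the epoxy carbinol hydrobenzoin ketal F3, and aqueous CF3CO2H in CH2Cl2 removes the diol, so the fallback comes back to the route at 12.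

Step 4. The prenyl unit may be transferred through its γ-carbon to give the 1,1-dimethylallyl isomer, oxidative addition may be slow beside the free phenol, and protodeiodination may compete. The fallback forms the C–C bond by a sigmatropic shift, not by cross-coupling, and sets out from 5, which makes step 3 unnecessary. O-Alkylation with 3-chloro-3-methylbut-1-yne (DBU, CuCl2·2H2O cat., MeCN, 0 °C) should give the 1,1-dimethylpropargyl ether F4. Semi-hydrogenation (H2, Pd/CaCO3 poisoned with Pb(OAc)2, quinoline, EtOAc) should give the 1,1-dimethylallyl ether F5. Aromatic Claisen rearrangement (PhNEt2, 140 °C) then moves the allyl unit with inversion to the unhindered ortho carbon C4', and the fallback comes back to the route at 8.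

Step 8. The new tertiary hydroxyl may be lost from the enolate with aromatisation to the hydroquinone, the oxirane may migrate to the C3' hydroxyl before it is opened, and selenolate may be tied up in reversible conjugate addition at C2'. The fallback replaces nucleophilic opening by single-electron transfer and sets out from 12. SmI2 in THF/MeOH at –90 °C should cleave the C5'–O bond through the C6' ketyl and protonate the samarium enolate at once. It comes back to the route at 13 and forms no compound outside the list (F0).

**Further compounds**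

F1 | step 6 | analogue of 9 in which the C6' dimethyl ketal is replaced by the (4R,5R)-4,5-diphenyl-1,3-dioxolane ketal (hydrobenzoin ketal dienone) | COc1ccc2cc(C3=CC(=O)C(CC=C(C)C)=CC34O[C@H](c5ccccc5)[C@@H](c5ccccc5)O4)c(=O)oc2c1
F2 | step 6 | (4'R,5'S)-4',5'-epoxide of F1 (epoxy hydrobenzoin ketal) | COc1ccc2cc(C3=CC(=O)[C@]4(CC=C(C)C)O[C@@H]4C35O[C@H](c6ccccc6)[C@@H](c6ccccc6)O5)c(=O)oc2c1
F3 | step 6 | C3' carbinol of F2, C3' epimers (epoxy carbinol hydrobenzoin ketal) | COc1ccc2cc(C3=CC(O)[C@]4(CC=C(C)C)O[C@@H]4C35O[C@H](c6ccccc6)[C@@H](c6ccccc6)O5)c(=O)oc2c1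
F4 | step 4 | 7-methoxy-3-[2-methoxy-5-(2-methylbut-3-yn-2-yloxy)phenyl]-2H-chromen-2-one (1,1-dimethylpropargyl ether) | COc1ccc2cc(-c3cc(OC(C)(C)C#C)ccc3OC)c(=O)oc2c1
F5 | step 4 | 7-methoxy-3-[2-methoxy-5-(2-methylbut-3-en-2-yloxy)phenyl]-2H-chromen-2-one (1,1-dimethylallyl ether) | COc1ccc2cc(-c3cc(OC(C)(C)C=C)ccc3OC)c(=O)oc2c1
F0 | step 8 | none | none
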